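## Retrosynthetic overview

The strategy rests on the C5–C10 bond shared by rings A and B. It joins quaternary C10 (C14 methyl, next to the C1 carbinol) to C5 (next to the C4=C15 methylene), which is the imprint of a 1(10)-epoxygermacr-4-ene opened across its ten-membered ring.
Late stage: the free side-chain alcohol comes from desilylation, and the 3β-OH comes from allylic oxidation at C3 followed by an oxidation/reduction correction, both on a 1β-hydroxyeudesma-4(15),11(13)-diene.
Key disconnection: C5–C10, leading back to the (1R,10R)-1(10)-epoxide of a 6α-acyloxygermacra-4,11(13)-dien-12-oate, by a radical transannular closure with trivalent titanium.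
The O6–acyl bond is made by Mitsunobu inversion of the 6β-alcohol, and C6–C7 by chromium-mediated macro-allylation. The open chain comes from (2E,6E)-farnesol (C1–C10, C14, C15) and methyl acrylate (C11–C13, OMe) through a Morita–Baylis–Hillman union at C7–C11.
Ring order: the ten-membered carbocycle is closed first, then rings A and B are formed together by one bond.

Key step: step 15

Assumption: cyclic compounds carry germacrane/eudesmane numbering (C14 on C10 is β). The ligand antipode that leads to the (6S,7S) series cannot be predicted for a macrocyclic closure, so it is to be fixed in a pilot run; both antipodes derive from D- or L-valinol.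

## Route

Step 1
Reactants: 1 (2E,6E)-farnesol
Product: 2 (2E,6E)-farnesyl tert-butyldimethylsilyl ether
Conditions: TBSCl, imidazole, CH2Cl2, 0 °C to rt
Reagents that add atoms: tert-butyldimethylsilyl chloride, CC(C)(C)[Si](C)(C)Cl
Why: Imidazole-promoted O-silylation of the primary allylic alcohol masks the future C6 terminus during the chain degradation.

Step 2
Reactants: 2 farnesyl TBS ether
Product: 3 10-bromo-11-hydroxy-10,11-dihydrofarnesyl TBS ether (farnesol numbering, racemic at C10, 2E,6E)
Conditions: NBS (1.05 equiv), THF/H2O, 0 °C
Reagents that add atoms: N-bromosuccinimide, O=C1CCC(=O)N1Br; water, O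
Why: In aqueous THF, electrophilic bromohydrin formation should pick the terminal, least hindered trisubstituted alkene, with water opening the bromonium ion at the tertiary carbon; the racemic centre is excised later.

Step 3
Reactants: 3 terminal bromohydrin
Product: 4 10,11-epoxyfarnesyl TBS ether (racemic, 2E,6E)
Conditions: K2CO3, MeOH, rt
Reagents that add atoms: none
Why: Base-induced intramolecular Williamson-type displacement of bromide by the tertiary alkoxide closes the oxirane and leaves the silyl ether untouched.

Step 4
Reactants: 4 terminal epoxide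
Product: 6 (4E,8E)-10-(tert-butyldimethylsilyloxy)-4,8-dimethyldeca-4,8-dienal, via 10,11-diol 5 (not isolated)
Conditions: H5IO6 (1.2 equiv), THF/Et2O, 0 °C, short contact
Reagents that add atoms: water, O (taken up in diol 5 and lost again with acetone)
Why: Periodic acid hydrates the epoxide and cleaves the glycol at once (Malaprade-type cleavage), removing three carbons as acetone and leaving the aldehyde carbon that becomes C7; a primary TBS ether tolerates the brief cold exposure.

Step 5
Reactants: 6 trisnor aldehyde; 7 methyl acrylate
Product: 8 methyl (6E,10E)-12-(tert-butyldimethylsilyloxy)-3-hydroxy-6,10-dimethyl-2-methylidenedodeca-6,10-dienoate (racemic carbinol)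
Conditions: DABCO (0.5 equiv), 7 (5 equiv), MeOH, rt, several days
Reagents that add atoms: none
Why: In the Morita–Baylis–Hillman reaction the amine–acrylate zwitterion adds to the unhindered aliphatic aldehyde and forms C7–C11; the racemic carbinol centre is erased in the next step.

Step 6
Reactants: 8 Morita–Baylis–Hillman alcohol
Product: 9 methyl (2Z,6E,10E)-2-(bromomethyl)-12-(tert-butyldimethylsilyloxy)-6,10-dimethyldodeca-2,6,10-trienoate
Conditions: NBS, Me2S (premixed), CH2Cl2, 0 °C to rt
Reagents that add atoms: N-bromosuccinimide, O=C1CCC(=O)N1Br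
Why: The premixed sulfonium reagent activates the hydroxyl and bromide attacks the methylene terminus (SN2′ bromination of a Morita–Baylis–Hillman alcohol). Allylic strain places the chain trans to the ester (Z), and no free NBS remains to touch the two trisubstituted alkenes.

Step 7
Reactants: 9 silyl-protected allylic bromide
Product: 10 methyl (2Z,6E,10E)-2-(bromomethyl)-12-hydroxy-6,10-dimethyldodeca-2,6,10-trienoate
Conditions: camphorsulfonic acid (10 mol %), MeOH/CH2Cl2, 0 °C
Reagents that add atoms: none
Why: Acid-catalysed methanolysis of the primary silyl ether is chosen over fluoride salts or amine-buffered reagents, which would displace the reactive 2-(bromomethyl)enoate bromide.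

Step 8
Reactants: 10 allylic alcohol
Product: 11 methyl (2Z,6E,10E)-2-(bromomethyl)-6,10-dimethyl-12-oxododeca-2,6,10-trienoate
Conditions: activated MnO2 (15 equiv), CH2Cl2, rt
Reagents that add atoms: none
Why: Neutral MnO2 oxidation of a primary allylic alcohol gives the E-enal without alkene isomerisation and without touching the allylic bromide.

Step 9
Reactants: 11 bromo enal
Product: 12 methyl (6S,7S)-6-(trimethylsilyloxy)germacra-1(10),4,11(13)-trien-12-oate (1(10)E,4E; 6β-O, 7α-H)
Conditions: CrCl2 (20 mol %), C2-symmetric 1,8-bis(4-isopropyl-4,5-dihydrooxazol-2-yl)-3,6-diphenyl-9H-carbazole (24 mol %) of the enantiomeric series that gives (6S,7S)-12, i-Pr2NEt (40 mol %), Mn (3 equiv), TMSCl (2 equiv), THF, rt, 11 added by syringe pump over 20 h (final 3 mM)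
Reagents that add atoms: trimethylsilyl chloride, C[Si](C)(C)Cl
Why: Proposed new method: two divalent chromium centres reduce the allylic C–Br bond to a ligand-bound 2-(methoxycarbonyl)allylchromium species that adds through its γ-carbon C7 to the enal carbonyl C6 in a closed chair transition state, C8 being cis to the CH2Cr arm and hence axial, which should give the 6,7-syn pair, while the C2-symmetric tridentate ligand on chromium selects the aldehyde face and with it the absolute (6S,7S) sense, and TMSCl silylates the chromium alkoxide, frees the metal for re-reduction by Mn and blocks lactonisation onto C12; the closest known reaction types are the ligand-free CrCl2-mediated Nozaki–Hiyama–Kishi closure of ten-membered rings from such bromo enals and the intermolecular catalytic enantioselective 2-(alkoxycarbonyl)allylation of aldehydes with this ligand family, whose merger on an achiral macrocyclisation precursor has not been shown.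

Step 10
Reactants: 12 silyl ether
Product: 13 methyl (6S,7S)-6-hydroxygermacra-1(10),4,11(13)-trien-12-oate (6β-OH, 7α-H; 6-epi series)
Conditions: 10% aq. citric acid, THF, 0 °C; used at once
Reagents that add atoms: none
Why: Mild hydrolysis of the very labile secondary TMS ether frees the alcohol without an alkoxide stage, so neither lactonisation nor acid-induced transannular cyclisation should set in.

Step 11
Reactants: 14 methyl 2-(hydroxymethyl)acrylate
Product: 15 methyl 2-[(tert-butyldimethylsilyloxy)methyl]acrylate
Conditions: TBSCl, imidazole, CH2Cl2, 0 °C to rt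
Reagents that add atoms: tert-butyldimethylsilyl chloride, CC(C)(C)[Si](C)(C)Cl
Why: O-silylation of the primary alcohol keeps the side-chain hydroxyl out of the Mitsunobu, radical and oxidation steps.

Step 12
Reactants: 15 silylated ester
Product: 16 2-[(tert-butyldimethylsilyloxy)methyl]acrylic acid
Conditions: LiOH·H2O (1.5 equiv), THF/H2O, 0 °C to rt, work-up at pH 4 (1 M HCl)
Reagents that add atoms: lithium hydroxide, [Li+].[OH-]
Why: Saponification of the unhindered methyl ester proceeds by acyl–oxygen cleavage, and the primary TBS ether survives the mild base and the brief pH 4 work-up.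

Step 13
Reactants: 13 6β-alcohol; 16 protected acid
Product: 17 methyl (6R,7S)-6-{2-[(tert-butyldimethylsilyloxy)methyl]acryloyloxy}germacra-1(10),4,11(13)-trien-12-oate (1(10)E,4E; 6α-O, 7α-H)
Conditions: PPh3 (2 equiv), DIAD (2 equiv), 16 (2 equiv), toluene, −20 °C to rt
Reagents that add atoms: none
Why: In the Mitsunobu esterification the activated 6β-oxygen is displaced by the carboxylate of 16 in an SN2 process with inversion, which sets the 6α-ester, leaves C7 untouched and never exposes a free 6α-alkoxide that could lactonise onto C12.

Step 14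
Reactants: 17 germacratriene ester
Product: 18 (1R,10R)-1,10-epoxide of 17 (4E; 6α-acyloxy, 7α-H)
Conditions: dimethyldioxirane (1.0 equiv, acetone solution), CH2Cl2, −40 to −20 °C
Reagents that add atoms: dimethyldioxirane, CC1(C)OO1
Why: Electrophilic dioxirane epoxidation should pick the 1(10)-alkene, because the 4(5)-alkene is deactivated by the allylic ester and both acrylates are electron-poor. Only the outer face of the E-alkene is open in the conformer with C14 and C15 on the β face (C6 and C7 substituents pseudo-equatorial), which gives the (1R,10R)-oxirane, and the neutral medium avoids premature cyclisation.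

Step 15
Reactants: 18 1(10)-epoxide
Product: 19 methyl 6α-{2-[(tert-butyldimethylsilyloxy)methyl]acryloyloxy}-1β-hydroxy-5αH,7αH-eudesma-4(15),11(13)-dien-12-oate (10β-methyl, trans-decalin)
Conditions: Cp2TiCl2 (2.5 equiv), Mn dust (8 equiv), THF (dry, degassed), rt, 18 added slowly (5 mM); aq. NaH2PO4 work-up
Reagents that add atoms: none
Why: Cp2TiCl (trivalent titanium, made from Cp2TiCl2 and Mn) binds the oxirane oxygen and breaks the C10–O bond homolytically, so that O1 stays on C1 as a titanium alkoxide and a tertiary radical sits on C10; this radical adds across the ring to C5 of the facing C4=C5 alkene, and the tertiary C4 radical is trapped by a second Cp2TiCl and loses a C15 hydrogen by β-hydride elimination to release the C4=C15 methylene. The closest known reaction type is the Cp2TiCl-mediated transannular radical cyclisation of 1(10)-epoxygermacranolides to 1β-hydroxyeudesm-4(15)-enes, the radical twin of the acid-induced germacrene epoxide cyclisation, used here on the ring-opened 6-acyloxy 12-methyl ester. The single new bond C5–C10 closes ring A (C1, C2, C3, C4, C5, C10) in the 6-endo-trig mode and ring B (C5, C6, C7, C8, C9, C10) in the 6-exo-trig mode. C1 is not touched and keeps its epoxide configuration (equatorial 1β-OH), while C10 and C5 are set together by the crossed chair–chair conformer of the E,E-ring, in which C14 and C15 both stand on the β face and the inner lobes at C10 and C5 face each other, so that C14 ends axial β and H5 axial α. The step needs transannular closure to outrun 6-endo attack of the nucleophilic C10 radical on C13 of the C7 acrylate, simple reduction and deoxygenation, and it needs hydrogen loss from C15 and not from C3. The first should be secured by the parallel, closely stacked radical/alkene pair with the C6 ester and C7 acrylate pseudo-equatorial and turned outward, by slow addition and by strict exclusion of water, and the second by the bulky titanium centre reaching only the unhindered methyl hydrogens.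

Step 16
Reactants: 19 eudesmadiene
Product: 20 1β,3α-dihydroxy analogue of 19 (axial 3α-OH)
Conditions: SeO2 (0.5 equiv), t-BuOOH (2.5 equiv, decane), CH2Cl2, 0 °C to rt
Reagents that add atoms: tert-butyl hydroperoxide, CC(C)(C)OO; selenium dioxide (oxygen relay), O=[Se]=O
Why: Selenium dioxide allylic hydroxylation (ene reaction, then [2,3]-sigmatropic shift) touches only the electron-rich C4=C15 alkene and takes the axial C3 hydrogen instead of the tertiary C5–H crowded by the C6 ester. Oxygen should be delivered axially (3α), and any 3-ketone formed by over-oxidation simply joins the next step.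

Step 17
Reactants: 20 1β,3α-diol
Product: 21 1β-hydroxy-3-oxo-4(15)-ene analogue of 19
Conditions: activated MnO2 (30 equiv), CH2Cl2, rt
Reagents that add atoms: none
Why: MnO2 oxidises allylic alcohols only, so the saturated 1β-carbinol stays. A large excess offsets the slower reaction of an axial allylic alcohol, and the neutral medium spares the base-sensitive β-hydroxy α-methylene ketone.

Step 18
Reactants: 21 exocyclic enone
Product: 22 1β,3β-dihydroxy analogue of 19 (equatorial 3β-OH)
Conditions: CeCl3·7H2O (1.2 equiv), NaBH4 (1.0 equiv), MeOH, −78 °C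
Reagents that add atoms: none
Why: Luche reduction gives clean 1,2-addition, with hydride arriving axially from the α face of the ring A chair to leave the equatorial 3β-alcohol; at −78 °C the two acrylate esters are not reduced.

Step 19
Reactants: 22 silyl-protected diol
Product: 23 CNP0247525.1, methyl (1R,3S,5S,6S,7S,10R)-1β,3β-dihydroxy-6α-[2-(hydroxymethyl)acryloyloxy]eudesma-4(15),11(13)-dien-12-oate
Conditions: HF·pyridine, pyridine, THF, 0 °C to rt
Reagents that add atoms: none
Why: Buffered fluoride-mediated desilylation removes the primary TBS ether without basic conditions, so no acyl migration, conjugate addition or lactonisation is expected.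

## Compound list

1 | (2E,6E)-farnesol | OC/C=C(C)/CC/C=C(C)/CCC=C(C)C | starting material
2 | (2E,6E)-farnesyl TBS ether | CC(C)(C)[Si](C)(C)OC/C=C(C)/CC/C=C(C)/CCC=C(C)C | intermediate
3 | 10-bromo-11-hydroxy-10,11-dihydrofarnesyl TBS ether (racemic) | CC(C)(C)[Si](C)(C)OC/C=C(C)/CC/C=C(C)/CCC(Br)C(C)(C)O | intermediate
4 | 10,11-epoxyfarnesyl TBS ether (racemic) | CC(C)(C)[Si](C)(C)OC/C=C(C)/CC/C=C(C)/CCC1OC1(C)C | intermediate
5 | 10,11-dihydroxy-10,11-dihydrofarnesyl TBS ether (racemic, not isolated) | CC(C)(C)[Si](C)(C)OC/C=C(C)/CC/C=C(C)/CCC(O)C(C)(C)O | intermediate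
6 | (4E,8E)-10-(tert-butyldimethylsilyloxy)-4,8-dimethyldeca-4,8-dienal | CC(C)(C)[Si](C)(C)OC/C=C(C)/CC/C=C(C)/CCC=O | intermediate
7 | methyl acrylate | C=CC(=O)OC | starting material
8 | Morita–Baylis–Hillman alcohol (racemic) | CC(C)(C)[Si](C)(C)OC/C=C(C)/CC/C=C(C)/CCC(O)C(=C)C(=O)OC | intermediate
9 | (2Z,6E,10E)-2-(bromomethyl)enoate TBS ether | CC(C)(C)[Si](C)(C)OC/C=C(C)/CC/C=C(C)/CC/C=C(\CBr)C(=O)OC | intermediate
10 | (2Z,6E,10E)-2-(bromomethyl)-12-hydroxy trienoate | OC/C=C(C)/CC/C=C(C)/CC/C=C(\CBr)C(=O)OC | intermediate
11 | (2Z,6E,10E)-2-(bromomethyl)-12-oxo trienoate (bromo enal) | O=C/C=C(C)/CC/C=C(C)/CC/C=C(\CBr)C(=O)OC | intermediate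
12 | methyl (6S,7S)-6-(trimethylsilyloxy)germacra-1(10)E,4E,11(13)-trien-12-oate | C[Si](C)(C)O[C@H]1/C=C(C)/CC/C=C(C)/CC[C@H]1C(=C)C(=O)OC | intermediate
13 | methyl (6S,7S)-6-hydroxygermacra-1(10)E,4E,11(13)-trien-12-oate | O[C@H]1/C=C(C)/CC/C=C(C)/CC[C@H]1C(=C)C(=O)OC | intermediate
14 | methyl 2-(hydroxymethyl)acrylate | C=C(CO)C(=O)OC | starting material
15 | methyl 2-[(tert-butyldimethylsilyloxy)methyl]acrylate | C=C(CO[Si](C)(C)C(C)(C)C)C(=O)OC | intermediate
16 | 2-[(tert-butyldimethylsilyloxy)methyl]acrylic acid | C=C(CO[Si](C)(C)C(C)(C)C)C(=O)O | intermediate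
17 | (6R,7S)-6α-acyloxygermacra-1(10)E,4E,11(13)-trien-12-oate | C=C(CO[Si](C)(C)C(C)(C)C)C(=O)O[C@@H]1/C=C(C)/CC/C=C(C)/CC[C@H]1C(=C)C(=O)OC | intermediate
18 | (1R,10R)-1,10-epoxide of 17 | C=C(CO[Si](C)(C)C(C)(C)C)C(=O)O[C@@H]1/C=C(C)/CC[C@H]2O[C@]2(C)CC[C@H]1C(=C)C(=O)OC | intermediate
19 | 6α-acyloxy-1β-hydroxyeudesma-4(15),11(13)-dien-12-oate | C=C(CO[Si](C)(C)C(C)(C)C)C(=O)O[C@@H]1[C@H]2C(=C)CC[C@@H](O)[C@]2(C)CC[C@H]1C(=C)C(=O)OC | intermediate
20 | 1β,3α-diol | C=C(CO[Si](C)(C)C(C)(C)C)C(=O)O[C@@H]1[C@H]2C(=C)[C@H](O)C[C@@H](O)[C@]2(C)CC[C@H]1C(=C)C(=O)OC | intermediate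
21 | 1β-hydroxy-4(15)-en-3-one | C=C(CO[Si](C)(C)C(C)(C)C)C(=O)O[C@@H]1[C@H]2C(=C)C(=O)C[C@@H](O)[C@]2(C)CC[C@H]1C(=C)C(=O)OC | intermediate
22 | 1β,3β-diol, side chain silylated | C=C(CO[Si](C)(C)C(C)(C)C)C(=O)O[C@@H]1[C@H]2C(=C)[C@@H](O)C[C@@H](O)[C@]2(C)CC[C@H]1C(=C)C(=O)OC | intermediate
23 | CNP0247525.1 | C=C(CO)C(=O)O[C@@H]1[C@H]2C(=C)[C@@H](O)C[C@@H](O)[C@]2(C)CC[C@H]1C(=C)C(=O)OC | target

## Step count and risks

Total step count: 19. Longest linear sequence: 17 (steps 1–10 and 13–19, from farnesol).

**1. Step 9.** What may go wrong:
- weak enantiofacial control by the ligand in a strained macrocyclic transition state;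
- slow catalyst turnover at high dilution;
- ligand-free background allylation, or oligomerisation.

The fallback sets out from 11 and returns at 13, using only known chemistry. The ring is closed in the racemic series with stoichiometric CrCl2 (divalent chromium, 5 equiv) and TMSCl in THF/DMF under high dilution. This ligand-free Nozaki–Hiyama–Kishi closure is established for bromo enals of this type. It gives 12 together with its mirror image, methyl (6R,7R)-6-(trimethylsilyloxy)germacra-1(10),4,11(13)-trien-12-oate F1. Citric acid cleavage as in step 10 then gives 13 and methyl (6R,7R)-6-hydroxygermacra-1(10),4,11(13)-trien-12-oate F2. The two alcohols are separated by preparative chromatography on a chiral stationary phase (amylose or cellulose carbamate). The absolute configuration is assigned through MTPA esters, and 13 goes on to step 13.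

**2. Step 13.** What may go wrong:
- SN2′ attack at C4, or elimination to a triene;
- transannular participation of the 1(10)-alkene;
- capture of the activated C6 by the neighbouring C12 ester carbonyl, leading to lactonisation.

All of these are favoured by a bulky, weakly acidic carboxylic acid. The fallback sets out from 13 and returns at 17. It separates the inversion from the transfer of the acyl chain. Mitsunobu displacement with the small, strongly acidic chloroacetic acid (PPh3, DIAD, toluene, −20 °C) gives methyl (6R,7S)-6-(chloroacetoxy)germacra-1(10),4,11(13)-trien-12-oate F3. Neutral cleavage with thiourea and NaHCO3 in EtOH/THF frees methyl (6R,7S)-6-hydroxygermacra-1(10),4,11(13)-trien-12-oate F4 without an alkoxide stage. F4 is acylated at once, with retention, with 16 under Steglich conditions (DCC, DMAP, CH2Cl2, −10 °C) to give 17.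

**3. Step 15.** What may go wrong:
- diversion of the C10 radical onto the C7 acrylate;
- premature reduction of the C10 or C4 radical;
- deoxygenation of the oxirane back to the alkene;
- hydrogen loss toward C3.

The fallback sets out from 18 and returns at 20. It replaces the radical manifold by the cationic one and makes use of the endocyclic alkene isomer. BF3·OEt2 in CH2Cl2 at −78 °C opens the oxirane with anti attack of C5 on C10, giving the same 1β-OH, 10β-methyl, 5α-H array. The C4 cation then loses a proton to give 19, which rejoins at step 16, together with the 6α-acyloxy-1β-hydroxyeudesma-3,11(13)-dien-12-oate F5. A Schenck ene reaction of F5 (O2, tetraphenylporphyrin, light, CH2Cl2, 0 °C) proceeds from the α face opposite the axial C14 methyl with abstraction of a C15 hydrogen. It gives the 3α-hydroperoxy-1β-hydroxyeudesma-4(15),11(13)-dien-12-oate F6, and PPh3 reduces F6 to 20.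

## Further compounds

F1 | step 9 | methyl (6R,7R)-6-(trimethylsilyloxy)germacra-1(10)E,4E,11(13)-trien-12-oate | C[Si](C)(C)O[C@@H]1/C=C(C)/CC/C=C(C)/CC[C@@H]1C(=C)C(=O)OC
F2 | step 9 | methyl (6R,7R)-6-hydroxygermacra-1(10)E,4E,11(13)-trien-12-oate | O[C@@H]1/C=C(C)/CC/C=C(C)/CC[C@@H]1C(=C)C(=O)OC
F3 | step 13 | methyl (6R,7S)-6-(chloroacetoxy)germacra-1(10)E,4E,11(13)-trien-12-oate | ClCC(=O)O[C@@H]1/C=C(C)/CC/C=C(C)/CC[C@H]1C(=C)C(=O)OC
F4 | step 13 | methyl (6R,7S)-6-hydroxygermacra-1(10)E,4E,11(13)-trien-12-oate | O[C@@H]1/C=C(C)/CC/C=C(C)/CC[C@H]1C(=C)C(=O)OC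
F5 | step 15 | 6α-acyloxy-1β-hydroxyeudesma-3,11(13)-dien-12-oate | C=C(CO[Si](C)(C)C(C)(C)C)C(=O)O[C@@H]1[C@H]2C(C)=CC[C@@H](O)[C@]2(C)CC[C@H]1C(=C)C(=O)OC
F6 | step 15 | 3α-hydroperoxy-1β-hydroxyeudesma-4(15),11(13)-dien-12-oate | C=C(CO[Si](C)(C)C(C)(C)C)C(=O)O[C@@H]1[C@H]2C(=C)[C@H](OO)C[C@@H](O)[C@]2(C)CC[C@H]1C(=C)C(=O)OC
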